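**Retrosynthetic overview**
1. Target ⇐ angelate and (R)-2-methylbutanoate esters put on last; the enal CHO comes from glycol cleavage of a dioxolane that also served as the stereocontrol element.
2. cis-Fused α-methylene-γ-lactone ⇐ C7/C8 epoxide: acetate-dianion opening at C7, lactonisation with inversion at C8, α-methylenation.
3. Epoxy diol ⇐ cyclohex-7-ene-6,9-diol ⇐ double methylenation (C10 CHO → vinyl, C4 C=O → C=CH2) of a keto-aldehyde cycloadduct.
4. Cyclohexene (C5, C6, C9, C10 set at once) ⇐ Diels–Alder of (1E,3E)-1,4-diacetoxybutadiene with an (S)-glycerate-derived 4-oxo-enal.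
5. Ring order: carbocycle by cycloaddition, then a transient oxirane, then the γ-lactone.

Assumption: methyl (S)-2,2-dimethyl-1,3-dioxolane-4-carboxylate, (R)-2-methylbutanoic acid and (1E,3E)-buta-1,3-diene-1,4-diyl diacetate are bought as such.
Convention: ring carbons carry the elemanolide numbers of the target (C5–C10; C1/C2 vinyl, C3/C4/C15 propenal unit, C11–C13 lactone carbons). "Down" is the ring face of the C10 methyl and "up" the face of the C10 vinyl (or the CHO that becomes it). In the target the C5 side chain, 6-O and 9-O are down; C11 and 8-O are up.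

Step 1
Reactants: 1 methyl (S)-2,2-dimethyl-1,3-dioxolane-4-carboxylate; 2 N,O-dimethylhydroxylamine hydrochloride
Product: 3 (S)-N-methoxy-N,2,2-trimethyl-1,3-dioxolane-4-carboxamide
Conditions: iPrMgCl (3 equiv), THF, −20 to 0 °C
Reagents that add atoms: N,O-dimethylhydroxylamine hydrochloride, CNOC.Cl
Why: Weinreb amidation of the ester by the magnesium amide, which leaves the purchased α-stereocentre untouched.

Step 2
Reactants: 3 (S)-N-methoxy-N,2,2-trimethyl-1,3-dioxolane-4-carboxamide; 4 2-methylprop-1-enylmagnesium bromide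
Product: 5 (S)-1-(2,2-dimethyl-1,3-dioxolan-4-yl)-3-methylbut-2-en-1-one
Conditions: THF, −10 to 0 °C; aq. NH4Cl
Reagents that add atoms: 2-methylprop-1-enylmagnesium bromide, CC(C)=C[Mg]Br
Why: Weinreb ketone synthesis, where the chelated tetrahedral intermediate stops at the enone and the α'-centre is not enolised.

Step 3
Reactants: 5 (S)-1-(2,2-dimethyl-1,3-dioxolan-4-yl)-3-methylbut-2-en-1-one; 6 selenium dioxide
Product: 7 (S,E)-4-(2,2-dimethyl-1,3-dioxolan-4-yl)-2-methyl-4-oxobut-2-enal
Conditions: SeO2 (1.3 equiv), 1,4-dioxane, 80 °C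
Reagents that add atoms: selenium dioxide, O=[Se]=O
Why: Riley allylic oxidation (ene reaction then 2,3-shift) of the methyl group trans to the acyl group gives the E 4-oxo-enal.

Step 4
Reactants: 7 (S,E)-4-(2,2-dimethyl-1,3-dioxolan-4-yl)-2-methyl-4-oxobut-2-enal; 8 (1E,3E)-buta-1,3-diene-1,4-diyl diacetate
Product: 9 keto-aldehyde cycloadduct (cyclohex-7-ene; C5 acyl, 6-OAc, 9-OAc and C10 methyl down, C10 CHO up)
Conditions: MgBr2·OEt2 (1.2 equiv), CH2Cl2, −20 °C to rt
Reagents that add atoms: (1E,3E)-buta-1,3-diene-1,4-diyl diacetate, CC(=O)O/C=C/C=C/OC(C)=O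
Why: Diels–Alder cycloaddition in which the s-cis enone, held as a MgBr2 chelate between the ketone and the dioxolane oxygen, reacts ketone-endo on the face away from the dioxolane CH2, so the (S) centre sets C5 and C10 while the E,E-diene places both acetoxy groups (C6, C9) cis to the acyl group.

Step 5
Reactants: 9 keto-aldehyde cycloadduct; 10 dibromomethane
Product: 11 triene diacetate (C10 vinyl up; C5 1-(dioxolanyl)vinyl, 6-OAc, 9-OAc down)
Conditions: Zn, CH2Br2, TiCl4, THF/CH2Cl2, 0 °C to rt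
Reagents that add atoms: dibromomethane, BrCBr
Why: Takai–Lombardo methylenation converts the aldehyde and the hindered ketone in one operation without base, so the β-acetoxy ketone neither eliminates nor epimerises at C5.

Step 6
Reactants: 11 triene diacetate
Product: 12 triene diol (6-OH and 9-OH down)
Conditions: K2CO3 (cat.), MeOH, 0 °C to rt
Reagents that add atoms: none
Why: Zemplén-type transesterification removes both acetates with no stereocentre at risk.

Step 7
Reactants: 12 triene diol; 13 tert-butyl hydroperoxide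
Product: 14 epoxy diol (7,8-epoxide down, cis to both hydroxyls)
Conditions: VO(acac)2 (5 mol %), t-BuOOH, CH2Cl2, 0 °C to rt
Reagents that add atoms: tert-butyl hydroperoxide, CC(C)(C)OO
Why: Hydroxyl-directed vanadium-catalysed epoxidation (Sharpless–Michaelson) delivers oxygen syn to the two allylic hydroxyls and only to the ring alkene.

Step 8
Reactants: 14 epoxy diol; 15 tert-butyldimethylsilyl chloride
Product: 16 6-O-silyl epoxy alcohol (9-OH free)
Conditions: TBSCl (1.1 equiv), imidazole, DMF, 0 °C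
Reagents that add atoms: tert-butyldimethylsilyl chloride, C[Si](C)(Cl)C(C)(C)C
Why: Silylation picks the C6 hydroxyl because the C9 hydroxyl sits next to the quaternary C10.

Step 9
Reactants: 16 6-O-silyl epoxy alcohol; 17 acetic acid
Product: 18 hydroxy acid (C7 CH2CO2H up; 8-OH and 9-OH down)
Conditions: CH3CO2H, LiN(iPr)2 (2 equiv per acid), THF–DMPU, 0 to 45 °C; cold dilute HCl to pH 3
Reagents that add atoms: acetic acid (used as its dilithium dianion), CC(=O)O
Why: Creger-type epoxide opening by dilithioacetate, trans-diaxial (Fürst–Plattner) at C7 from the open upper face, sets C7 with inversion and leaves the C8 oxygen down.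

Step 10
Reactants: 18 hydroxy acid
Product: 19 cis-fused γ-lactone (C11 and 8-O up; 9-OH down)
Conditions: PPh3, DIAD, THF (0.01 M), 0 °C to rt
Reagents that add atoms: none
Why: Intramolecular Mitsunobu lactonisation, in which the carboxylate displaces the activated C8 hydroxyl with inversion; the neopentyl C9 hydroxyl cannot be displaced.

Step 11
Reactants: 19 cis-fused γ-lactone; 20 N,N-dimethylmethyleneiminium iodide
Product: 23 9-hydroxy α-methylene lactone, via Mannich base 21 (not isolated), via ammonium iodide 22 (not isolated)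
Conditions: LiN(iPr)2 (2.5 equiv), THF, −78 °C; CH2=NMe2+ I−; then MeI, MeOH; then NaHCO3, CH2Cl2/H2O
Reagents that add atoms: N,N-dimethylmethyleneiminium iodide, C=[N+](C)C.[I-]
Why: Eschenmoser aminomethylation of the lactone enolate followed by quaternisation and Hofmann-type elimination installs the exocyclic methylene.

Step 12
Reactants: 23 9-hydroxy α-methylene lactone; 24 (R)-2-methylbutanoic acid
Product: 25 9-O-[(R)-2-methylbutanoyl] lactone (6-OTBS)
Conditions: EDC·HCl, DMAP, CH2Cl2, rt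
Reagents that add atoms: (R)-2-methylbutanoic acid, CC[C@@H](C)C(=O)O
Why: Steglich esterification of the only free hydroxyl brings in the last stereocentre from the purchased acid without enolising it.

Step 13
Reactants: 25 9-O-[(R)-2-methylbutanoyl] lactone
Product: 26 6-hydroxy lactone
Conditions: HF·pyridine, pyridine/THF, 0 °C to rt
Reagents that add atoms: none
Why: Buffered fluoride desilylation spares the acetonide, the esters and the methylene lactone.

Step 14
Reactants: 26 6-hydroxy lactone; 27 angelic acid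
Product: 28 6-O-angeloyl acetonide
Conditions: 2,4,6-Cl3C6H2COCl, Et3N, toluene, rt; then 26, 80 °C
Reagents that add atoms: angelic acid, C/C=C(/C)C(=O)O
Why: Yamaguchi esterification through the mixed anhydride, run without DMAP, acylates the hindered C6 hydroxyl while keeping the Z geometry of the angelate.

Step 15
Reactants: 28 6-O-angeloyl acetonide
Product: 30 CNP0295282.1 (target), via vicinal diol 29 (not isolated)
Conditions: H5IO6, EtOAc, rt
Reagents that add atoms: none
Why: Periodic acid hydrolyses the terminal acetonide and cleaves the resulting glycol (Malaprade) to the conjugated aldehyde, removing the stereocentre that steered step 4.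

**Compound list**
1 | methyl (S)-2,2-dimethyl-1,3-dioxolane-4-carboxylate | COC(=O)[C@@H]1COC(C)(C)O1 | starting material
2 | N,O-dimethylhydroxylamine hydrochloride | CNOC.Cl | starting material
3 | (S)-N-methoxy-N,2,2-trimethyl-1,3-dioxolane-4-carboxamide | CON(C)C(=O)[C@@H]1COC(C)(C)O1 | intermediate
4 | 2-methylprop-1-enylmagnesium bromide | CC(C)=C[Mg]Br | starting material
5 | (S)-1-(2,2-dimethyl-1,3-dioxolan-4-yl)-3-methylbut-2-en-1-one | CC(C)=CC(=O)[C@@H]1COC(C)(C)O1 | intermediate
6 | selenium dioxide | O=[Se]=O | starting material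
7 | (S,E)-4-(2,2-dimethyl-1,3-dioxolan-4-yl)-2-methyl-4-oxobut-2-enal | O=C/C(C)=C/C(=O)[C@@H]1COC(C)(C)O1 | intermediate
8 | (1E,3E)-buta-1,3-diene-1,4-diyl diacetate | CC(=O)O/C=C/C=C/OC(C)=O | starting material
9 | keto-aldehyde cycloadduct: 6,9-diacetoxy-10-formyl-10-methyl-5-[(S)-2,2-dimethyl-1,3-dioxolane-4-carbonyl]cyclohex-7-ene; acyl, both OAc and CH3 down, CHO up | O=C[C@@]1(C)[C@H](C(=O)[C@@H]2COC(C)(C)O2)[C@H](OC(C)=O)C=C[C@@H]1OC(C)=O | intermediate
10 | dibromomethane | BrCBr | starting material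
11 | triene diacetate: 6,9-diacetoxy-10-methyl-10-vinyl-5-[1-(2,2-dimethyl-1,3-dioxolan-4-yl)vinyl]cyclohex-7-ene; same spatial arrangement as 9 (dioxolane carbon now labelled R by priority change) | C=C[C@@]1(C)[C@H](C(=C)[C@@H]2COC(C)(C)O2)[C@H](OC(C)=O)C=C[C@@H]1OC(C)=O | intermediate
12 | triene diol: as 11 with 6-OH and 9-OH (both down) | C=C[C@@]1(C)[C@H](C(=C)[C@@H]2COC(C)(C)O2)[C@H](O)C=C[C@@H]1O | intermediate
13 | tert-butyl hydroperoxide | CC(C)(C)OO | starting material
14 | epoxy diol: 7,8-epoxide down, cis to 6-OH and 9-OH | C=C[C@@]1(C)[C@H](C(=C)[C@@H]2COC(C)(C)O2)[C@H](O)[C@@H]3O[C@@H]3[C@@H]1O | intermediate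
15 | tert-butyldimethylsilyl chloride | C[Si](C)(Cl)C(C)(C)C | starting material
16 | 6-O-TBS epoxy alcohol (9-OH free) | C=C[C@@]1(C)[C@H](C(=C)[C@@H]2COC(C)(C)O2)[C@H](O[Si](C)(C)C(C)(C)C)[C@@H]3O[C@@H]3[C@@H]1O | intermediate
17 | acetic acid | CC(=O)O | starting material
18 | hydroxy acid: C7 CH2CO2H up, 8-OH and 9-OH down, 6-OTBS down | C=C[C@@]1(C)[C@H](C(=C)[C@@H]2COC(C)(C)O2)[C@H](O[Si](C)(C)C(C)(C)C)[C@@H](CC(=O)O)[C@H](O)[C@@H]1O | intermediate
19 | cis-fused 12,8-lactone: C11 and 8-O up, 9-OH down, 6-OTBS down | C=C[C@@]1(C)[C@H](C(=C)[C@@H]3COC(C)(C)O3)[C@H](O[Si](C)(C)C(C)(C)C)[C@H]2CC(=O)O[C@H]2[C@@H]1O | intermediate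
20 | N,N-dimethylmethyleneiminium iodide | C=[N+](C)C.[I-] | starting material
21 | Mannich base: 19 carrying CH2NMe2 at C11 (epimer mixture) | C=C[C@@]1(C)[C@H](C(=C)[C@@H]3COC(C)(C)O3)[C@H](O[Si](C)(C)C(C)(C)C)[C@H]2C(CN(C)C)C(=O)O[C@H]2[C@@H]1O | intermediate
22 | ammonium iodide: 21 N-methylated | C=C[C@@]1(C)[C@H](C(=C)[C@@H]3COC(C)(C)O3)[C@H](O[Si](C)(C)C(C)(C)C)[C@H]2C(C[N+](C)(C)C)C(=O)O[C@H]2[C@@H]1O.[I-] | intermediate
23 | 9-hydroxy α-methylene lactone (6-OTBS) | C=C[C@@]1(C)[C@H](C(=C)[C@@H]3COC(C)(C)O3)[C@H](O[Si](C)(C)C(C)(C)C)[C@H]2C(=C)C(=O)O[C@H]2[C@@H]1O | intermediate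
24 | (R)-2-methylbutanoic acid | CC[C@@H](C)C(=O)O | starting material
25 | 9-O-[(R)-2-methylbutanoyl] α-methylene lactone (6-OTBS) | C=C[C@@]1(C)[C@H](C(=C)[C@@H]3COC(C)(C)O3)[C@H](O[Si](C)(C)C(C)(C)C)[C@H]2C(=C)C(=O)O[C@H]2[C@@H]1OC(=O)[C@H](C)CC | intermediate
26 | 6-hydroxy lactone (6-OH down) | C=C[C@@]1(C)[C@H](C(=C)[C@@H]3COC(C)(C)O3)[C@H](O)[C@H]2C(=C)C(=O)O[C@H]2[C@@H]1OC(=O)[C@H](C)CC | intermediate
27 | angelic acid, (Z)-2-methylbut-2-enoic acid | C/C=C(/C)C(=O)O | starting material
28 | 6-O-angeloyl acetonide | C=C[C@@]1(C)[C@H](C(=C)[C@@H]3COC(C)(C)O3)[C@H](OC(=O)/C(C)=C\C)[C@H]2C(=C)C(=O)O[C@H]2[C@@H]1OC(=O)[C@H](C)CC | intermediate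
29 | vicinal diol: 28 without the isopropylidene group | C=C[C@@]1(C)[C@H](C(=C)[C@@H](O)CO)[C@H](OC(=O)/C(C)=C\C)[C@H]2C(=C)C(=O)O[C@H]2[C@@H]1OC(=O)[C@H](C)CC | intermediate
30 | CNP0295282.1: (5R,6S,7R,8R,9R,10S)-6-angeloyloxy-9-[(R)-2-methylbutanoyloxy]-15-oxoelema-1,3,11(13)-trien-12,8-olide | C=C[C@@]1(C)[C@H](C(=C)C=O)[C@H](OC(=O)/C(C)=C\C)[C@H]2C(=C)C(=O)O[C@H]2[C@@H]1OC(=O)[C@H](C)CC | target

**Totals**
Total step count: 15. Longest linear sequence: 15 steps (1 → 30).

**Steps most likely to fail, each with a fallback**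

Step 4 (face and endo control, and rate, of a cycloaddition that builds a quaternary centre). Set out from 7 and replace the magnesium chelate by an internal hydrogen bond as the controlling element. Aqueous acetic acid removes the acetonide to give (S,E)-5,6-dihydroxy-2-methyl-4-oxohex-2-enal F1. TBSCl and imidazole silylate the primary hydroxyl to give the α'-hydroxy enone (S,E)-6-(tert-butyldimethylsilyloxy)-5-hydroxy-2-methyl-4-oxohex-2-enal F2. This is heated with 8 in toluene at 60 °C, where the O–H···O=C bond fixes the same syn-planar arrangement and should shield the same face, giving the silyl hydroxy-ketone cycloadduct F3. HF·pyridine frees the diol cycloadduct F4, and 2,2-dimethoxypropane with PPTS re-forms the acetonide, which comes back to the route at 9.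

Step 9 (carbon nucleophile on a hindered, all-cis epoxide). Set out from 16 and use the smaller, more nucleophilic lithioacetonitrile (LiCH2CN, THF, −78 °C to rt) to open the epoxide at C7, giving the hydroxy nitrile F5. Hydrolysis with KOH in aqueous ethanol at reflux, then acidification, comes back to the route at 18.

Step 10 (Mitsunobu closure may go by acyl transfer with retention, or stall at the crowded C8 hydroxyl). Set out from 18 and separate activation from displacement. TMSCHN2 gives the methyl ester F6. MsCl with 2,4,6-collidine at −20 °C sulfonylates the less hindered C8 hydroxyl to give the C8 mesylate F7. LiOH in aqueous THF then saponifies the ester, and the carboxylate displaces the mesylate from the upper face with inversion, which comes back to the route at 19.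

**Further compounds**
F1 | step 4 | (S,E)-5,6-dihydroxy-2-methyl-4-oxohex-2-enal | O=C/C(C)=C/C(=O)[C@@H](O)CO
F2 | step 4 | (S,E)-6-(tert-butyldimethylsilyloxy)-5-hydroxy-2-methyl-4-oxohex-2-enal | O=C/C(C)=C/C(=O)[C@@H](O)CO[Si](C)(C)C(C)(C)C
F3 | step 4 | silyl hydroxy-ketone cycloadduct (ring as in 9; side chain C(=O)CH(OH)CH2OTBS) | O=C[C@@]1(C)[C@H](C(=O)[C@@H](O)CO[Si](C)(C)C(C)(C)C)[C@H](OC(C)=O)C=C[C@@H]1OC(C)=O
F4 | step 4 | diol cycloadduct (ring as in 9; side chain C(=O)CH(OH)CH2OH) | O=C[C@@]1(C)[C@H](C(=O)[C@@H](O)CO)[C@H](OC(C)=O)C=C[C@@H]1OC(C)=O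
F5 | step 9 | hydroxy nitrile (as 18 with CH2CN at C7) | C=C[C@@]1(C)[C@H](C(=C)[C@@H]2COC(C)(C)O2)[C@H](O[Si](C)(C)C(C)(C)C)[C@@H](CC#N)[C@H](O)[C@@H]1O
F6 | step 10 | methyl ester of 18 | C=C[C@@]1(C)[C@H](C(=C)[C@@H]2COC(C)(C)O2)[C@H](O[Si](C)(C)C(C)(C)C)[C@@H](CC(=O)OC)[C@H](O)[C@@H]1O
F7 | step 10 | C8 mesylate of the methyl ester | C=C[C@@]1(C)[C@H](C(=C)[C@@H]2COC(C)(C)O2)[C@H](O[Si](C)(C)C(C)(C)C)[C@@H](CC(=O)OC)[C@H](OS(C)(=O)=O)[C@@H]1O
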